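**Plan**
- Numbering: isoflavan numbering is used, with O1 and C2–C4 in ring C, C4a–C8a in ring A, C1'–C6' in ring B, and ring D as the dimethylpyran.
- Retrosynthetic cuts, in order: the 7-O–Si bond; ring D (C5'–CH= and O4'–CMe2, back to 3-methylbut-2-enal); ring B at C1'–C6'; C3'–prenyl; C2'–C3'; ring C at C3–C4 and O1–C2.
- Enabling feature: ring B carries oxygen on C2' and C4', the prenyl group on C3' between them, and only hydrogen on C6'. C1'–C6' therefore unfolds to a 2-prenyl-1,3-diketone ending in an aldehyde-level carbon, already at the oxidation level of the arene.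
- Forward order: ring A is bought. Ring C closes first (C3–C4). The C3 acetic acid arm (C1', C2') is extended by C3'–C6', and C3' is prenylated. Ring B closes at C1'–C6'. Ring D closes last at O4'/C5', the only open ortho position.
- Stereochemistry: the single stereocentre C3 (R) comes from an enantioselective intramolecular Stetter reaction. Once the C4 ketone is removed, C3 is no longer alpha to a carbonyl.

Key step: step 8

Assumption: the (5aS,10bR) antipode of the aminoindanol-derived triazolium salt is taken to give the (R)-chromanone 5; both antipodes are commercial, and the other one would be used if the sense of induction proved opposite.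

Step 1
Reactants: 1 2,4-dihydroxybenzaldehyde
Product: 2 2-hydroxy-4-(triisopropylsilyloxy)benzaldehyde
Conditions: i-Pr3SiCl (1.05 equiv), imidazole, CH2Cl2, 0 °C to rt
Reagents that add atoms: chlorotriisopropylsilane, CC(C)[Si](Cl)(C(C)C)C(C)C
Why: Silyl ether formation: the C2 hydroxyl is hydrogen-bonded to and flanked by the formyl group, so the bulky chlorosilane should take only the more acidic, unhindered C4 hydroxyl.

Step 2
Reactants: 2 2-hydroxy-4-(triisopropylsilyloxy)benzaldehyde; 3 ethyl (E)-4-bromobut-2-enoate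
Product: 4 ethyl (E)-4-[2-formyl-5-(triisopropylsilyloxy)phenoxy]but-2-enoate
Conditions: K2CO3 (dry), acetone, rt to 40 °C
Reagents that add atoms: none
Why: Williamson ether synthesis: the remaining phenoxide displaces the primary allylic bromide by SN2 under a dry carbonate base mild enough to spare the hindered aryl silyl ether and the E-enoate.

Step 3
Reactants: 4 ethyl (E)-4-[2-formyl-5-(triisopropylsilyloxy)phenoxy]but-2-enoate
Product: 5 ethyl (R)-2-[4-oxo-7-(triisopropylsilyloxy)chroman-3-yl]acetate
Conditions: (5aS,10bR)-2-(pentafluorophenyl)-5a,10b-dihydro-4H,6H-indeno[2,1-b][1,2,4]triazolo[4,3-d][1,4]oxazin-2-ium tetrafluoroborate (10 mol %), KN(SiMe3)2 (10 mol %), toluene, rt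
Reagents that add atoms: none
Why: Enantioselective intramolecular Stetter reaction: the triazolylidene turns the formyl carbon into an acyl anion equivalent that adds 6-exo-trig to the beta carbon of the E-enoate (new C3–C4 bond, ring C), and the aminoindanol backbone shields one enoate face, which sets C3 as R.

Step 4
Reactants: 5 ethyl (R)-2-[4-oxo-7-(triisopropylsilyloxy)chroman-3-yl]acetate
Product: 7 ethyl (R)-2-[7-(triisopropylsilyloxy)chroman-3-yl]acetate, via chroman-4-ol 6 (not isolated)
Conditions: H2 (4 bar), Pd/C (10 wt %), AcOH–EtOAc, 40 °C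
Reagents that add atoms: none
Why: Catalytic hydrogenation of the aryl ketone followed by benzylic hydrogenolysis: the C4–O bond of 6 is activated by the para 7-oxygen and the ortho O1, and C3 should be untouched in the weakly acidic medium.

Step 5
Reactants: 7 ethyl (R)-2-[7-(triisopropylsilyloxy)chroman-3-yl]acetate
Product: 9 (R)-2-[7-(triisopropylsilyloxy)chroman-3-yl]acetic acid, via trimethylstannyl ester 8 (not isolated)
Conditions: Me3SnOH, ClCH2CH2Cl, 70 °C; then 1 M HCl wash
Reagents that add atoms: trimethyltin hydroxide, C[Sn](C)(C)O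
Why: Tin hydroxide ester cleavage: the ethyl ester is exchanged for stannyl ester 8 under neutral, non-aqueous conditions and freed by the acid wash, which avoids the free hydroxide that would attack an aryl silyl ether.

Step 6
Reactants: 9 (R)-2-[7-(triisopropylsilyloxy)chroman-3-yl]acetic acid; 10 4,4-dimethoxybutan-2-one
Product: 13 (R)-6,6-dimethoxy-1-[7-(triisopropylsilyloxy)chroman-3-yl]hexane-2,4-dione, via acyl imidazole 11 (not isolated), via lithium enolate 12 (not isolated)
Conditions: 9, 1,1'-carbonyldiimidazole, THF, rt; added to 10 (2.5 equiv) and LiN(i-Pr)2 (2.5 equiv), THF, −78 to −40 °C; aq NH4Cl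
Reagents that add atoms: none
Why: Crossed Claisen-type C-acylation: LiN(i-Pr)2 at −78 °C deprotonates 10 at its methyl group (kinetic enolate 12, away from the acetal so that no methanol is lost), acyl imidazole 11 acylates it at carbon (new C2'–C3' bond), and the extra enolate absorbs the acidic proton of 13.

Step 7
Reactants: 13 (R)-6,6-dimethoxy-1-[7-(triisopropylsilyloxy)chroman-3-yl]hexane-2,4-dione
Product: 15 (R)-6,6-dimethoxy-3-(3-methylbut-2-enyl)-1-[7-(triisopropylsilyloxy)chroman-3-yl]hexane-2,4-dione (C3' epimers and enol forms), via sodium diketonate 14 (not isolated)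
Conditions: NaH (1.0 equiv), THF–DMF, 0 °C; prenyl bromide (1.0 equiv), 0 °C to rt
Reagents that add atoms: 1-bromo-3-methylbut-2-ene, CC(C)=CCBr
Why: C-alkylation of a beta-diketone: the soft enolate 14 attacks the soft primary allylic bromide by SN2 at C3', the only doubly activated carbon, so the prenyl group lands between the two future phenol oxygens, and one equivalent each of base and bromide limits a second alkylation.

Step 8
Reactants: 15 (R)-6,6-dimethoxy-3-(3-methylbut-2-enyl)-1-[7-(triisopropylsilyloxy)chroman-3-yl]hexane-2,4-dione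
Product: 19 (R)-2-(3-methylbut-2-enyl)-4-[7-(triisopropylsilyloxy)chroman-3-yl]benzene-1,3-diol, via hexatriene 16 (not isolated), via methoxycyclohexadiene 17 (not isolated), via bis(trimethylsilyl) ether 18 (not isolated)
Conditions: Me3SiOTf (3.5 equiv), Et3N (6 equiv), toluene, 0 °C to rt; decant from Et3NH·OTf; 110 °C; then pyridinium p-toluenesulfonate (cat.), MeOH, rt to 40 °C
Reagents that add atoms: none
Why: Proposed new method: aqueous acid is avoided, because a free 3,5-dioxo aldehyde closes through the C2' enol oxygen onto C6' and dehydrates to a 4-pyranone faster than the weakly acidic C1' can react, so the aldol is run in silylated form. Me3SiOTf/Et3N silylates both diketone oxygens and strips one acetal methoxy group as Me3SiOMe, giving triene 16, the fully enolised chain C1'H=C2'(OSiMe3)–C3'(prenyl)=C4'(OSiMe3)–C5'H=C6'H(OMe). At 110 °C the nucleophilic terminus C1' bonds to the aldehyde-level terminus C6' in a thermal disrotatory 6π electrocyclisation, the pericyclic counterpart of a 6-(enolendo) aldol closure, so ring B appears as 17; the pyridinium salt in MeOH then expels the allylic C6' methoxy group (aromatisation to 18) and cleaves the two aryl Me3Si ethers while the i-Pr3Si ether stays. The closest known reactions are the double enol silylation of 2-alkyl-1,3-diketones, the silyl triflate/amine conversion of acetals into enol ethers, electrocyclisation–elimination benzannulations of oxygenated hexatrienes, and the TiCl4-mediated cycloaromatisation of 1,3-bis(silyloxy)dienes with acetals. The step needs C- over O-closure and enolisation at C1' rather than C5': both oxygens are blocked by silicon, C5' becomes vinylic once the acetal has eliminated so that C1' is the only carbon left to lose a proton, and closure from C3' would give a four-membered ring. No stereocentre is formed, the sp3 centres C1' and C6' of 17 vanish on aromatisation, and C3 is only allylic in 16, with its hydrogen turned away from the triene in the expected (Z)-enol silane, so it should keep its configuration.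

Step 9
Reactants: 19 (R)-2-(3-methylbut-2-enyl)-4-[7-(triisopropylsilyloxy)chroman-3-yl]benzene-1,3-diol; 20 3-methylbut-2-enal
Product: 22 (R)-2,2-dimethyl-8-(3-methylbut-2-enyl)-6-[7-(triisopropylsilyloxy)chroman-3-yl]-2H-chromen-7-ol, via ortho-quinone methide 21 (not isolated)
Conditions: 20 (2 equiv), ethylenediammonium diacetate (20 mol %), toluene, 110 °C
Reagents that add atoms: none
Why: Knoevenagel-type condensation followed by oxa-6π electrocyclisation (formal [3+3] chromene annulation): C5' is the only free position ortho or para to a ring B hydroxyl (C1' and C3' are substituted, C6' is meta to both), so dehydration to 21 and closure through O4' give ring D in one orientation, while the silyl ether keeps ring A out of the reaction.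

Step 10
Reactants: 22 (R)-2,2-dimethyl-8-(3-methylbut-2-enyl)-6-[7-(triisopropylsilyloxy)chroman-3-yl]-2H-chromen-7-ol
Product: 23 (R)-6-(7-hydroxychroman-3-yl)-2,2-dimethyl-8-(3-methylbut-2-enyl)-2H-chromen-7-ol (CNP0331403.1)
Conditions: Bu4NF, AcOH (1:1), THF, 0 °C
Reagents that add atoms: none
Why: Fluoride desilylation: the strong Si–F bond drives cleavage of the aryl silyl ether, and the acetic acid buffer keeps the medium near neutral, so the prenyl group, the chromene and C3 should not be affected.

**Compound list**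
1 | 2,4-dihydroxybenzaldehyde | O=Cc1ccc(O)cc1O | starting material
2 | 2-hydroxy-4-(triisopropylsilyloxy)benzaldehyde | O=Cc1ccc(O[Si](C(C)C)(C(C)C)C(C)C)cc1O | intermediate
3 | ethyl (E)-4-bromobut-2-enoate | CCOC(=O)/C=C/CBr | starting material
4 | ethyl (E)-4-[2-formyl-5-(triisopropylsilyloxy)phenoxy]but-2-enoate | CCOC(=O)/C=C/COc1cc(O[Si](C(C)C)(C(C)C)C(C)C)ccc1C=O | intermediate
5 | ethyl (R)-2-[4-oxo-7-(triisopropylsilyloxy)chroman-3-yl]acetate | CCOC(=O)C[C@@H]1COc2cc(O[Si](C(C)C)(C(C)C)C(C)C)ccc2C1=O | intermediate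
6 | ethyl 2-[(3R)-4-hydroxy-7-(triisopropylsilyloxy)chroman-3-yl]acetate (C4 epimers) | CCOC(=O)C[C@@H]1COc2cc(O[Si](C(C)C)(C(C)C)C(C)C)ccc2C1O | intermediate
7 | ethyl (R)-2-[7-(triisopropylsilyloxy)chroman-3-yl]acetate | CCOC(=O)C[C@@H]1COc2cc(O[Si](C(C)C)(C(C)C)C(C)C)ccc2C1 | intermediate
8 | trimethylstannyl (R)-2-[7-(triisopropylsilyloxy)chroman-3-yl]acetate | C[Sn](C)(C)OC(=O)C[C@@H]1COc2cc(O[Si](C(C)C)(C(C)C)C(C)C)ccc2C1 | intermediate
9 | (R)-2-[7-(triisopropylsilyloxy)chroman-3-yl]acetic acid | OC(=O)C[C@@H]1COc2cc(O[Si](C(C)C)(C(C)C)C(C)C)ccc2C1 | intermediate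
10 | 4,4-dimethoxybutan-2-one | CC(=O)CC(OC)OC | starting material
11 | (R)-1-(imidazol-1-yl)-2-[7-(triisopropylsilyloxy)chroman-3-yl]ethanone | O=C(C[C@@H]1COc2cc(O[Si](C(C)C)(C(C)C)C(C)C)ccc2C1)n1ccnc1 | intermediate
12 | lithium 4,4-dimethoxybut-1-en-2-olate | [Li+].C=C([O-])CC(OC)OC | intermediate
13 | (R)-6,6-dimethoxy-1-[7-(triisopropylsilyloxy)chroman-3-yl]hexane-2,4-dione | COC(OC)CC(=O)CC(=O)C[C@@H]1COc2cc(O[Si](C(C)C)(C(C)C)C(C)C)ccc2C1 | intermediate
14 | sodium enolate of 13 | [Na+].COC(OC)CC(=O)C=C([O-])C[C@@H]1COc2cc(O[Si](C(C)C)(C(C)C)C(C)C)ccc2C1 | intermediate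
15 | (R)-6,6-dimethoxy-3-(3-methylbut-2-enyl)-1-[7-(triisopropylsilyloxy)chroman-3-yl]hexane-2,4-dione | COC(OC)CC(=O)C(CC=C(C)C)C(=O)C[C@@H]1COc2cc(O[Si](C(C)C)(C(C)C)C(C)C)ccc2C1 | intermediate
16 | (R)-3-[(5E)-6-methoxy-3-(3-methylbut-2-enyl)-2,4-bis(trimethylsilyloxy)hexa-1,3,5-trien-1-yl]-7-(triisopropylsilyloxy)chroman | CO/C=C/C(O[Si](C)(C)C)=C(CC=C(C)C)C(O[Si](C)(C)C)=C[C@@H]1COc2cc(O[Si](C(C)C)(C(C)C)C(C)C)ccc2C1 | intermediate
17 | (3R)-3-[6-methoxy-3-(3-methylbut-2-enyl)-2,4-bis(trimethylsilyloxy)cyclohexa-2,4-dien-1-yl]-7-(triisopropylsilyloxy)chroman | COC1C=C(O[Si](C)(C)C)C(CC=C(C)C)=C(O[Si](C)(C)C)C1[C@@H]2COc3cc(O[Si](C(C)C)(C(C)C)C(C)C)ccc3C2 | intermediate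
18 | (R)-3-[3-(3-methylbut-2-enyl)-2,4-bis(trimethylsilyloxy)phenyl]-7-(triisopropylsilyloxy)chroman | CC(C)=CCc1c(O[Si](C)(C)C)ccc([C@@H]2COc3cc(O[Si](C(C)C)(C(C)C)C(C)C)ccc3C2)c1O[Si](C)(C)C | intermediate
19 | (R)-2-(3-methylbut-2-enyl)-4-[7-(triisopropylsilyloxy)chroman-3-yl]benzene-1,3-diol | CC(C)=CCc1c(O)ccc([C@@H]2COc3cc(O[Si](C(C)C)(C(C)C)C(C)C)ccc3C2)c1O | intermediate
20 | 3-methylbut-2-enal | CC(C)=CC=O | starting material
21 | ortho-quinone methide: 3-hydroxy-6-(3-methylbut-2-enylidene)-2-(3-methylbut-2-enyl)-4-[(3R)-7-(triisopropylsilyloxy)chroman-3-yl]cyclohexa-2,4-dienone | CC(C)=CC=C1C=C([C@@H]2COc3cc(O[Si](C(C)C)(C(C)C)C(C)C)ccc3C2)C(O)=C(CC=C(C)C)C1=O | intermediate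
22 | (R)-2,2-dimethyl-8-(3-methylbut-2-enyl)-6-[7-(triisopropylsilyloxy)chroman-3-yl]-2H-chromen-7-ol | CC(C)=CCc1c(O)c([C@@H]2COc3cc(O[Si](C(C)C)(C(C)C)C(C)C)ccc3C2)cc2c1OC(C)(C)C=C2 | intermediate
23 | (R)-6-(7-hydroxychroman-3-yl)-2,2-dimethyl-8-(3-methylbut-2-enyl)-2H-chromen-7-ol | CC(C)=CCc1c(O)c([C@@H]2COc3cc(O)ccc3C2)cc2c1OC(C)(C)C=C2 | target

Total step count: 10. Longest linear sequence: 10 steps (1 to 23).

**Steps most likely to fail**

1. Step 8.
   - What may go wrong: closure through oxygen may occur before both oxygens are silylated. The central C3'=C4' enol silane may adopt a geometry that cannot fold. A sigmatropic hydrogen shift from C3 in the minor enol silane geometry would erode the configuration.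
   - Fallback, from 9 back to 18, known chemistry only: MeLi (2 equiv) converts acid 9 into (R)-1-[7-(triisopropylsilyloxy)chroman-3-yl]propan-2-one F1. With t-BuOK in THF, the more substituted enolate (C1') adds to methyl acrylate in a Michael reaction (C1'–C6' bond) to give methyl 5-oxo-4-[(3R)-7-(triisopropylsilyloxy)chroman-3-yl]hexanoate F2. F2 closes in the same flask by Claisen condensation to 4-[(3R)-7-(triisopropylsilyloxy)chroman-3-yl]cyclohexane-1,3-dione F3. C-alkylation with prenyl bromide and K2CO3 in acetone gives 2-(3-methylbut-2-enyl)-4-[(3R)-7-(triisopropylsilyloxy)chroman-3-yl]cyclohexane-1,3-dione F4. Me3SiOTf/Et3N gives (3R)-3-[3-(3-methylbut-2-enyl)-2,4-bis(trimethylsilyloxy)cyclohexa-2,4-dien-1-yl]-7-(triisopropylsilyloxy)chroman F5. Dehydrogenation with 2,3-dichloro-5,6-dicyano-1,4-benzoquinone gives 18, whose methanolysis gives 19 as in the route.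

2. Step 6.
   - What may go wrong: the enolate may be acylated at oxygen, protons may exchange between product and enolate, or methanol may be lost by beta-elimination from the enolate on warming.
   - Fallback, from 7 back to 13: i-Bu2AlH in CH2Cl2 at −78 °C reduces ester 7 to (R)-2-[7-(triisopropylsilyloxy)chroman-3-yl]acetaldehyde F6. Aldol addition of lithium enolate 12 at −78 °C gives 5-hydroxy-1,1-dimethoxy-6-[(3R)-7-(triisopropylsilyloxy)chroman-3-yl]hexan-3-one F7. Oxidation with Dess–Martin periodinane gives 13.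

3. Step 4.
   - What may go wrong: the electron-rich aryl ketone may be reduced only slowly, and acid-catalysed enolisation during a long reaction would erode the C3 configuration.
   - Fallback, from 5 back to 7: NaBH4 with CeCl3·7H2O in MeOH at −20 °C reduces the ketone to chroman-4-ol 6, now isolated. Et3SiH with BF3·OEt2 in CH2Cl2 at −78 to −20 °C ionises the benzylic alcohol to the cation stabilised by the para oxygen and captures it with hydride (ionic deoxygenation) to give 7.

**Further compounds**
F1 | step 8 | (R)-1-[7-(triisopropylsilyloxy)chroman-3-yl]propan-2-one | CC(=O)C[C@@H]1COc2cc(O[Si](C(C)C)(C(C)C)C(C)C)ccc2C1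
F2 | step 8 | methyl 5-oxo-4-[(3R)-7-(triisopropylsilyloxy)chroman-3-yl]hexanoate | COC(=O)CCC(C(C)=O)[C@@H]1COc2cc(O[Si](C(C)C)(C(C)C)C(C)C)ccc2C1
F3 | step 8 | 4-[(3R)-7-(triisopropylsilyloxy)chroman-3-yl]cyclohexane-1,3-dione | O=C1CCC([C@@H]2COc3cc(O[Si](C(C)C)(C(C)C)C(C)C)ccc3C2)C(=O)C1
F4 | step 8 | 2-(3-methylbut-2-enyl)-4-[(3R)-7-(triisopropylsilyloxy)chroman-3-yl]cyclohexane-1,3-dione | CC(C)=CCC1C(=O)CCC([C@@H]2COc3cc(O[Si](C(C)C)(C(C)C)C(C)C)ccc3C2)C1=O
F5 | step 8 | (3R)-3-[3-(3-methylbut-2-enyl)-2,4-bis(trimethylsilyloxy)cyclohexa-2,4-dien-1-yl]-7-(triisopropylsilyloxy)chroman | CC(C)=CCC1=C(O[Si](C)(C)C)C([C@@H]2COc3cc(O[Si](C(C)C)(C(C)C)C(C)C)ccc3C2)CC=C1O[Si](C)(C)C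
F6 | step 6 | (R)-2-[7-(triisopropylsilyloxy)chroman-3-yl]acetaldehyde | O=CC[C@@H]1COc2cc(O[Si](C(C)C)(C(C)C)C(C)C)ccc2C1
F7 | step 6 | 5-hydroxy-1,1-dimethoxy-6-[(3R)-7-(triisopropylsilyloxy)chroman-3-yl]hexan-3-one | COC(OC)CC(=O)CC(O)C[C@@H]1COc2cc(O[Si](C(C)C)(C(C)C)C(C)C)ccc2C1
F0 | step 4 | none | none
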